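**Plan**
- Cuts (retrosynthesis): the two MOM ethers come off last. Ring B is cut at C1'–C2' and C5'–C6' into an aryl hex-2-ynoate (C1', C6', the ester and the propyl group) and 1,1-dimethoxy-3-(trimethylsilyloxy)buta-1,3-diene (C2' to C5'). The ynoate is cut at its acyl–O bond, and ring A at the aryl–acetyl bond and the central aryl C–O bond, back to olivetol.
- Enabling feature: ring B carries OMe at C2' and OH at C4' on the four-carbon edge C2'–C5', the oxygen pattern of a ketene-acetal/silyl-enol-ether diene. C1' (bearing the ester carbonyl) and C6' (bearing propyl) are the two alkyne carbons of a hex-2-ynoate.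
- Forward order: ring A is finished first from symmetric olivetol (central oxygen by lithiation–borylation–oxidation, acetyl by bromination, Br–Li exchange and Weinreb acylation). Its central hydroxyl is esterified with linear hex-2-ynoic acid, ring B is then built on that ester by [4+2] cycloaddition with aromatisation, and acid removes the MOM groups.
- Stereochemistry: the target has no stereocentre and no stereogenic double bond. Only regiochemistry must be controlled; it comes from the mirror symmetry of the ring A intermediates 2 to 6 and from the polarisation of diene and ynoate.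

Key step: step 11

Remark: the starting materials 1, 8, 13, 15 and 16 are taken as catalogue chemicals; the target is achiral, so no SMILES of the main route carries a stereodescriptor.

**Step 1**
Reactants: 1 olivetol (5-pentylbenzene-1,3-diol)
Product: 2 1,3-bis(methoxymethoxy)-5-pentylbenzene
Conditions: MOMCl (2.6 equiv), iPr2NEt, CH2Cl2, 0 °C to rt
Reagents that add atoms: chloromethyl methyl ether, COCCl
Why: Williamson-type O-alkylation of both phenols by the reactive α-chloro ether should give the bis-acetal, whose OMOM groups later direct metalation and tolerate organolithiums, fluoride and heat.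

**Step 2**
Reactants: 2 1,3-bis(methoxymethoxy)-5-pentylbenzene
Product: 5 2,6-bis(methoxymethoxy)-4-pentylphenol, via aryllithium 3 (not isolated), via lithium aryltrimethoxyborate 4 (not isolated)
Conditions: n-BuLi, THF, 0 °C to rt; B(OMe)3, −78 °C to rt; 30% H2O2, aq NaOH, 0 °C
Reagents that add atoms: hydrogen peroxide, OO (oxygen of the new hydroxyl); n-butyllithium, [Li]CCCC, and trimethyl borate, COB(OC)OC, leave lithium and boron only in 3 and 4
Why: Directed ortho-metalation should occur at the carbon flanked by both chelating OMOM groups, and borylation followed by peroxide oxidation (1,2-aryl shift from boron to oxygen) converts that C–Li bond into the central phenol.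

**Step 3**
Reactants: 5 2,6-bis(methoxymethoxy)-4-pentylphenol
Product: 6 tert-butyl[2,6-bis(methoxymethoxy)-4-pentylphenoxy]dimethylsilane
Conditions: TBSCl, imidazole, DMF, rt
Reagents that add atoms: tert-butyldimethylsilyl chloride, CC(C)(C)[Si](C)(C)Cl
Why: Imidazole-promoted O-silylation masks the only acidic proton, so that the phenol is not oxidised in the bromination and the later halogen–lithium exchange needs a single equivalent of n-BuLi.

**Step 4**
Reactants: 6 tert-butyl[2,6-bis(methoxymethoxy)-4-pentylphenoxy]dimethylsilane
Product: 7 [3-bromo-2,6-bis(methoxymethoxy)-4-pentylphenoxy](tert-butyl)dimethylsilane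
Conditions: NBS (1.0 equiv), MeCN, 0 °C, dark
Reagents that add atoms: N-bromosuccinimide, O=C1CCC(=O)N1Br
Why: Electrophilic aromatic bromination of the electron-rich ring can only occur at one of the two symmetry-equivalent C–H positions (each ortho to one OMOM and para to the other), so one equivalent of NBS under ionic, acid-free conditions should give a single monobromide.

**Step 5**
Reactants: 7 [3-bromo-2,6-bis(methoxymethoxy)-4-pentylphenoxy](tert-butyl)dimethylsilane; 8 N-methoxy-N-methylacetamide
Product: 11 1-[3-(tert-butyldimethylsilyloxy)-2,4-bis(methoxymethoxy)-6-pentylphenyl]ethan-1-one, via aryllithium 9 (not isolated), via lithium hemiaminal alkoxide 10 (not isolated)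
Conditions: n-BuLi, THF, −78 °C; then 8, −78 to 0 °C; then H2O
Reagents that add atoms: n-butyllithium, [Li]CCCC (lithium in 9 and 10 only)
Why: Bromine–lithium exchange at −78 °C is faster than attack on the silyl ether or acetals, and the OMOM-chelated aryllithium adds once to the Weinreb amide, whose chelated tetrahedral adduct releases the methyl ketone only on quench (Weinreb ketone synthesis).

**Step 6**
Reactants: 11 1-[3-(tert-butyldimethylsilyloxy)-2,4-bis(methoxymethoxy)-6-pentylphenyl]ethan-1-one
Product: 12 1-[3-hydroxy-2,4-bis(methoxymethoxy)-6-pentylphenyl]ethan-1-one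
Conditions: Bu4NF, AcOH, THF, 0 °C to rt
Reagents that add atoms: none
Why: Fluoride-induced desilylation cleaves the aryl O–Si bond selectively, and the acetic acid buffer protonates the phenoxide so that the ketone and the MOM acetals stay untouched.

**Step 7**
Reactants: 12 1-[3-hydroxy-2,4-bis(methoxymethoxy)-6-pentylphenyl]ethan-1-one; 13 hex-2-ynoic acid
Product: 14 3-acetyl-2,6-bis(methoxymethoxy)-4-pentylphenyl hex-2-ynoate
Conditions: DCC, DMAP (0.1 equiv), CH2Cl2, −10 °C to rt
Reagents that add atoms: none
Why: Steglich esterification should acylate even this 2,6-disubstituted phenol because the activated acid is linear and unhindered, while the 3-propyl group slows conjugate addition to the alkyne at low temperature.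

**Step 8**
Reactants: 15 acetyl chloride; 16 1,1-dichloroethene
Product: 18 4,4-dichlorobut-3-en-2-one, via 4,4,4-trichlorobutan-2-one 17 (not isolated)
Conditions: AlCl3, CH2Cl2, 0 °C to rt; ice quench; distillation (loss of HCl)
Reagents that add atoms: none
Why: Friedel–Crafts-type acylation of the alkene (acylium attack at the CH2 terminus, chloride capture of the dichlorocarbenium ion) followed by β-elimination of HCl should give the conjugated dichlorovinyl ketone.

**Step 9**
Reactants: 18 4,4-dichlorobut-3-en-2-one
Product: 19 4,4-dimethoxybut-3-en-2-one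
Conditions: NaOMe (2.1 equiv), MeOH, 0 °C to rt
Reagents that add atoms: sodium methoxide, [Na+].[O-]C
Why: Two successive conjugate addition–elimination steps (vinylogous nucleophilic acyl substitution) replace both β-chlorides by methoxide, and limiting the base to two equivalents avoids orthoester formation.

**Step 10**
Reactants: 19 4,4-dimethoxybut-3-en-2-one
Product: 20 1,1-dimethoxy-3-(trimethylsilyloxy)buta-1,3-diene
Conditions: Me3SiCl, Et3N, ZnCl2 (cat.), toluene, 40 °C; filtration and distillation under N2
Reagents that add atoms: chlorotrimethylsilane, C[Si](C)(C)Cl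
Why: Soft enolisation of the methyl ketone with O-silylation (silyl enol ether formation) turns the vinylogous ester into the cross-conjugated, electron-rich diene.

**Step 11**
Reactants: 14 3-acetyl-2,6-bis(methoxymethoxy)-4-pentylphenyl hex-2-ynoate; 20 1,1-dimethoxy-3-(trimethylsilyloxy)buta-1,3-diene
Product: 23 3-acetyl-2,6-bis(methoxymethoxy)-4-pentylphenyl 4-hydroxy-2-methoxy-6-propylbenzoate, via cyclohexadiene cycloadduct 21 (not isolated), via aryl trimethylsilyl ether 22 (not isolated)
Conditions: 20 (3–4 equiv), xylenes, 140 °C, sealed tube, N2; then 0.1 M aq HCl, THF, 0 °C, brief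
Reagents that add atoms: none
Why: The electron-rich diene 20 and the electron-poor alkyne of 14 should combine in a thermal, normal-electron-demand, asynchronous [4+2] cycloaddition in which the CH2 terminus of 20 (its most nucleophilic carbon) bonds to the propyl-bearing β-carbon (C5'–C6') and the ketene-acetal carbon bonds to the α-carbon (C1'–C2') to give 21, which loses methanol from the acetal carbon to give the aromatic silyl ether 22, whose labile aryl O–SiMe3 bond alone is cleaved by cold dilute acid. The closest known reaction type is the Diels–Alder reaction with aromatisation of 1,1-dialkoxy-3-silyloxybuta-1,3-dienes and 3-alkyl-substituted alkynoates, which gives 6-alkyl-4-hydroxy-2-alkoxybenzoates. Ring B is closed by an intermolecular cycloaddition, four carbons (C2' to C5') coming from the diene and two (C1', C6') from the alkyne, with both ring bonds formed in the same step and no chain cyclisation involved. No stereocentre is created, since the two sp3 ring carbons of 21 become aromatic. The step needs regioselectivity and chemoselectivity: the first is secured by matched polarisation (three oxygen donors raise the coefficient at the CH2 terminus, the ester makes the β-carbon the electrophilic end, and an aryl ester lowers the alkyne LUMO more than an alkyl ester would), the second by the absence of any Lewis acid, so that the hindered aryl ketone, the ester carbonyl and the MOM acetals are not attacked by the diene. The ring construction itself therefore distinguishes the methyl ether at C2' from the free hydroxyl at C4', and the doubly ortho-substituted ester never has to be made by acyl substitution.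

**Step 12**
Reactants: 23 3-acetyl-2,6-bis(methoxymethoxy)-4-pentylphenyl 4-hydroxy-2-methoxy-6-propylbenzoate
Product: 24 3-acetyl-2,6-dihydroxy-4-pentylphenyl 4-hydroxy-2-methoxy-6-propylbenzoate (CNP0112527.0)
Conditions: HCl (1.25 M in MeOH), CH2Cl2, 0 °C to rt
Reagents that add atoms: none
Why: Acid-catalysed transacetalisation transfers both methoxymethyl groups to methanol (which also keeps formaldehyde equivalents away from electron-rich ring B), while the benzoate, ortho-disubstituted on both the acyl and the phenol side, is too hindered for acid methanolysis.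

**Compound list**
1 | olivetol (5-pentylbenzene-1,3-diol) | CCCCCc1cc(O)cc(O)c1 | starting material
2 | 1,3-bis(methoxymethoxy)-5-pentylbenzene | CCCCCc1cc(OCOC)cc(OCOC)c1 | intermediate
3 | [2,6-bis(methoxymethoxy)-4-pentylphenyl]lithium (formed in the flask) | CCCCCc1cc(OCOC)c([Li])c(OCOC)c1 | intermediate
4 | lithium [2,6-bis(methoxymethoxy)-4-pentylphenyl]trimethoxyborate (formed in the flask) | [Li+].CO[B-](OC)(OC)c1c(OCOC)cc(CCCCC)cc1OCOC | intermediate
5 | 2,6-bis(methoxymethoxy)-4-pentylphenol | CCCCCc1cc(OCOC)c(O)c(OCOC)c1 | intermediate
6 | tert-butyl[2,6-bis(methoxymethoxy)-4-pentylphenoxy]dimethylsilane | CCCCCc1cc(OCOC)c(O[Si](C)(C)C(C)(C)C)c(OCOC)c1 | intermediate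
7 | [3-bromo-2,6-bis(methoxymethoxy)-4-pentylphenoxy](tert-butyl)dimethylsilane | CCCCCc1cc(OCOC)c(O[Si](C)(C)C(C)(C)C)c(OCOC)c1Br | intermediate
8 | N-methoxy-N-methylacetamide | CC(=O)N(C)OC | starting material
9 | {3-[tert-butyl(dimethyl)silyloxy]-2,4-bis(methoxymethoxy)-6-pentylphenyl}lithium (formed in the flask) | CCCCCc1cc(OCOC)c(O[Si](C)(C)C(C)(C)C)c(OCOC)c1[Li] | intermediate
10 | lithium 1-{3-[tert-butyl(dimethyl)silyloxy]-2,4-bis(methoxymethoxy)-6-pentylphenyl}-1-[methoxy(methyl)amino]ethan-1-olate (racemic, formed in the flask) | CCCCCc1cc(OCOC)c(O[Si](C)(C)C(C)(C)C)c(OCOC)c1C(C)(O[Li])N(C)OC | intermediate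
11 | 1-[3-(tert-butyldimethylsilyloxy)-2,4-bis(methoxymethoxy)-6-pentylphenyl]ethan-1-one | CCCCCc1cc(OCOC)c(O[Si](C)(C)C(C)(C)C)c(OCOC)c1C(C)=O | intermediate
12 | 1-[3-hydroxy-2,4-bis(methoxymethoxy)-6-pentylphenyl]ethan-1-one | CCCCCc1cc(OCOC)c(O)c(OCOC)c1C(C)=O | intermediate
13 | hex-2-ynoic acid | CCCC#CC(=O)O | starting material
14 | 3-acetyl-2,6-bis(methoxymethoxy)-4-pentylphenyl hex-2-ynoate | CCCC#CC(=O)Oc1c(OCOC)cc(CCCCC)c(C(C)=O)c1OCOC | intermediate
15 | acetyl chloride | CC(=O)Cl | starting material
16 | 1,1-dichloroethene | C=C(Cl)Cl | starting material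
17 | 4,4,4-trichlorobutan-2-one (formed in the flask) | CC(=O)CC(Cl)(Cl)Cl | intermediate
18 | 4,4-dichlorobut-3-en-2-one | CC(=O)C=C(Cl)Cl | intermediate
19 | 4,4-dimethoxybut-3-en-2-one | CC(=O)C=C(OC)OC | intermediate
20 | 1,1-dimethoxy-3-(trimethylsilyloxy)buta-1,3-diene | COC(OC)=CC(=C)O[Si](C)(C)C | intermediate
21 | 3-acetyl-2,6-bis(methoxymethoxy)-4-pentylphenyl 6,6-dimethoxy-2-propyl-4-(trimethylsilyloxy)cyclohexa-1,4-diene-1-carboxylate (formed in the flask) | CCCC1=C(C(=O)Oc2c(OCOC)cc(CCCCC)c(C(C)=O)c2OCOC)C(OC)(OC)C=C(O[Si](C)(C)C)C1 | intermediate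
22 | 3-acetyl-2,6-bis(methoxymethoxy)-4-pentylphenyl 2-methoxy-6-propyl-4-(trimethylsilyloxy)benzoate (formed in the flask) | CCCc1cc(O[Si](C)(C)C)cc(OC)c1C(=O)Oc1c(OCOC)cc(CCCCC)c(C(C)=O)c1OCOC | intermediate
23 | 3-acetyl-2,6-bis(methoxymethoxy)-4-pentylphenyl 4-hydroxy-2-methoxy-6-propylbenzoate | CCCCCc1cc(OCOC)c(OC(=O)c2c(CCC)cc(O)cc2OC)c(OCOC)c1C(C)=O | intermediate
24 | 3-acetyl-2,6-dihydroxy-4-pentylphenyl 4-hydroxy-2-methoxy-6-propylbenzoate (CNP0112527.0) | CCCCCc1cc(O)c(OC(=O)c2c(CCC)cc(O)cc2OC)c(O)c1C(C)=O | target

**Count**
Total step count: 12 (steps 1–7 ring A and the ynoate, steps 8–10 the diene, steps 11 and 12).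
Longest linear sequence: 9 steps (1–7, 11, 12) from olivetol.

**Steps most likely to fail**

Step 11. The 3-propyl group makes the alkyne a sluggish dienophile, so thermal decomposition, oligomerisation or adventitious desilylation of the diene may outrun the cycloaddition, and long heating may erode the MOM acetals. The fallback sets out from 12 and comes back at 23.
- 12 would be esterified with purchased hex-3-ynoic acid (DCC, catalytic DMAP, CH2Cl2) to 3-acetyl-2,6-bis(methoxymethoxy)-4-pentylphenyl hex-3-ynoate F1.
- Et3N would shift the triple bond of F1 into conjugation through its doubly activated CH2 group, giving racemic 3-acetyl-2,6-bis(methoxymethoxy)-4-pentylphenyl hexa-2,3-dienoate F2.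
- The conjugated C2=C3 bond of an allenoate is a much stronger dienophile and should take up 20 with the same orientation well below 100 °C. This gives 3-acetyl-2,6-bis(methoxymethoxy)-4-pentylphenyl 2,2-dimethoxy-6-propylidene-4-(trimethylsilyloxy)cyclohex-3-ene-1-carboxylate F3.
- Loss of methanol and migration of the exocyclic double bond into the ring lead to 22, and the same cold acid work-up to 23. The same two ring bonds are formed from the same diene.

Step 5. Proton transfer from the acetyl group of the Weinreb amide to the doubly ortho-substituted aryllithium, or slow addition at this crowded carbanion, would return debrominated arene. The fallback sets out from 7 and comes back at 11.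
- After the same Br–Li exchange, aryllithium 9 would be trapped with acetaldehyde, a small electrophile whose carbonyl addition outruns enolisation. This gives racemic 1-[3-(tert-butyldimethylsilyloxy)-2,4-bis(methoxymethoxy)-6-pentylphenyl]ethan-1-ol F4.
- Dess–Martin periodinane (NaHCO3, CH2Cl2) would oxidise this benzylic alcohol to 11.

Step 7. Slow acyl transfer to the 2,6-disubstituted phenol may let the activated acid rearrange to the N-acylurea, and DMAP may trigger conjugate addition or alkyne–allene isomerisation of the activated ynoate. The fallback sets out from 13 and 12 and comes back at 14.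
- 13 would be converted with oxalyl chloride and catalytic DMF (CH2Cl2, 0 °C) into hex-2-ynoyl chloride F5.
- 12 would be converted with NaH (1.0 equiv, THF, 0 °C) into sodium 3-acetyl-2,6-bis(methoxymethoxy)-4-pentylphenolate F6.
- Combining the two at −40 °C should give 14 by direct acylation of the phenolate, with neither carbodiimide nor nucleophilic catalyst present.

**Further compounds**
F1 | step 11 | 3-acetyl-2,6-bis(methoxymethoxy)-4-pentylphenyl hex-3-ynoate | CCC#CCC(=O)Oc1c(OCOC)cc(CCCCC)c(C(C)=O)c1OCOC
F2 | step 11 | 3-acetyl-2,6-bis(methoxymethoxy)-4-pentylphenyl hexa-2,3-dienoate (racemic allene) | CCC=C=CC(=O)Oc1c(OCOC)cc(CCCCC)c(C(C)=O)c1OCOC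
F3 | step 11 | 3-acetyl-2,6-bis(methoxymethoxy)-4-pentylphenyl 2,2-dimethoxy-6-propylidene-4-(trimethylsilyloxy)cyclohex-3-ene-1-carboxylate (racemic, alkene geometry not defined) | CCC=C1CC(O[Si](C)(C)C)=CC(OC)(OC)C1C(=O)Oc1c(OCOC)cc(CCCCC)c(C(C)=O)c1OCOC
F4 | step 5 | 1-[3-(tert-butyldimethylsilyloxy)-2,4-bis(methoxymethoxy)-6-pentylphenyl]ethan-1-ol (racemic) | CCCCCc1cc(OCOC)c(O[Si](C)(C)C(C)(C)C)c(OCOC)c1C(C)O
F5 | step 7 | hex-2-ynoyl chloride | CCCC#CC(=O)Cl
F6 | step 7 | sodium 3-acetyl-2,6-bis(methoxymethoxy)-4-pentylphenolate | CCCCCc1cc(OCOC)c([O-])c(OCOC)c1C(C)=O.[Na+]
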